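(The earlier runs and the new flask were generated by integration for an exercise, noise included.)

No constant of this chemistry is given, so one has to be read from the earlier runs.

| flask | starting material | second substrate | free catalyst | temperature | remark | time |
|---|---|---|---|---|---|---|
| alpha | 0.048 M | 0.70 equiv | 15 mol% (in portions, 3) | 69 °C | run made earlier; portions every 15 min |  |
| epsilon | 0.048 M | 1.1 equiv | 15 mol% (in portions, 3) | 77 °C | run made earlier; portions every 15 min |  |
| beta | 0.072 M | 0.50 equiv | 15 mol% (in portions, 3) | 69 °C | run made earlier; portions every 15 min |  |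
| dawn | 0.048 M | 0.500 equiv | 15 mol% (in portions, 3) | 80 °C | the portions of free catalyst follow each other after 15 min, the first at the start | 4.0 h |
| winter | 0.048 M | 0.500 equiv | 15 mol% | 65 °C | everything together at the start | 12 h |

| run | time / h | target / % |
|---|---|---|
| alpha | 0.833 | 2 |
| alpha | 1.50 | 6 |
| alpha | 2.50 | 15 |
| alpha | 3.00 | 19 |
| alpha | 4.00 | 24 |
| alpha | 5.00 | 29 |
| epsilon | 0.500 | 2 |
| epsilon | 1.00 | 10 |
| epsilon | 1.50 | 19 |
| epsilon | 2.00 | 23 |
| epsilon | 2.50 | 25 |
| epsilon | 3.00 | 32 |
| beta | 1.00 | 4 |
| beta | 2.50 | 17 |
| beta | 3.00 | 18 |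
| beta | 4.00 | 29 |
| beta | 5.00 | 40 |

(readings scatter by 2 percentage points)



- the flask that ends with the higher amount of target, in percent of the starting material charged, or "neither" when 2 percentage points or less lies between them (dawn / winter / neither)
- final target, as a percentage of the starting material charged, in dawn
- final target, as a percentage of the starting material charged, in winter

Alpha's last reading gives 0.0721 h⁻¹. That figure is the clock constant, a pseudo-first-order constant: the natural logarithm of one over the fraction of starting material not yet turned into target, divided by the time since the mean addition of free catalyst. For these portions that mean lies 15 min after the start; for winter it is the start itself.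

Beta reads 0.108 h⁻¹, which is 1.50 times alpha's at 1.50 times the [starting material], while [second substrate] is 0.0360 M against 0.0336 M. Read from one reading of each run, the clock rises in step with [starting material] and the free catalyst charged on it, which rise together here, and dawn and winter share alpha's 0.048 M.

Epsilon, at that same concentration, reads 0.140 h⁻¹. Held against alpha, this yields an apparent activation energy of 82.8 kJ mol⁻¹, on the assumption that epsilon's larger charge of second substrate does not alter the clock. Carried up to 80 °C, the constant becomes 0.179 h⁻¹, and dawn is reckoned at 48.8 %. Carried down to 65 °C, it becomes 0.0511 h⁻¹, and winter is reckoned at 45.8 %. By this reckoning dawn ends higher than winter by 3 percentage points, against a margin of 2 points.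

The weak link is epsilon's last reading, a jump from 25 % to 32 %. Epsilon's reading at 2.00 h gives 0.149 h⁻¹ instead, hence 90.7 kJ mol⁻¹, dawn 51.8 % and winter 44.8 %. The gap grows, so the call for dawn stands.

The forecast, which differs from this reckoning, named winter, with dawn at 30 % (21 % to 40 %) and winter at 35 % (24 % to 47 %), citing “Slowing from catalyst death and substrate depletion”.

Dawn ends at 50.6 % and winter at 46.4 %, so dawn gives more.

    starting material + free catalyst ⇌ catalyst intermediate A (K = 8.90 M⁻¹, k = 13.0 M⁻¹ min⁻¹, Ea = 49.0 kJ mol⁻¹, ΔH = −11.0 kJ mol⁻¹)
    catalyst intermediate A → free catalyst + target (k = 0.0690 min⁻¹, Ea = 93.0 kJ mol⁻¹)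
    second substrate + free catalyst ⇌ catalyst intermediate B (K = 17.0 M⁻¹, k = 1.00 M⁻¹ min⁻¹, Ea = 60.0 kJ mol⁻¹, ΔH = −5.00 kJ mol⁻¹)
    catalyst intermediate B → free catalyst + second product (k = 0.910 min⁻¹, Ea = 95.0 kJ mol⁻¹)
    second substrate ⇌ dormant form (K = 3.30, k = 0.0100 min⁻¹, Ea = 114 kJ mol⁻¹, ΔH = 4.00 kJ mol⁻¹)
    (constants at 80 °C)

At 4.00 h, dawn holds 83.7 % of its catalyst charge as free catalyst, 16.1 % as catalyst intermediate A and 0.259 % as catalyst intermediate B. Dawn's own clock constant comes to 0.188 h⁻¹. Winter's reckoned 0.0511 h⁻¹ puts winter, left until 20 h, at 64.0 % of target, and that flask holds 66.5 %.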